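**Retrosynthetic overview** (labdane numbering C1–C20 throughout)

- The target is the 8α-formate of labdanolic acid. The plan rests on ring B: C5–C10, the C17 methyl on C8 and the exocyclic C4 on C5 are the ring carbons, ring methyl and isopropenyl carbon of (R)-carvone, whose carbonyl carbon is C9.
- Ring B is bought. Ring A is the only ring made: C3–C4 is closed by an iron-hydride HAT radical cyclisation of the C4 radical onto a 2-sulfonylallyl arm on C10. C10 itself comes from two enolate alkylations of carvone.
- C9=O is methylenated (C11), and α-face hydroboration sets H-9α. Desulfonylation gives drimenol, and its aldehyde is joined at C11=C12 to a C12–C15 ylide that carries C13, made from 3-methylglutaric anhydride by desymmetrisation and Hunsdiecker degradation.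
- Hydrogenation of C11=C12, Mukaiyama hydration of C7=C8 (8α-OH), saponification and O-formylation finish the route.

Key step: step 5

Assumption (chemistry): the quinidine-derived catalyst (DHQD)2AQN is taken to open 3-methylglutaric anhydride to the (S)-hemiester, by analogy with the recalled sense of quinine/quinidine-mediated openings of 3-alkylglutaric anhydrides; should the sense be opposite, the pseudoenantiomer (DHQ)2AQN is used with no other change.

**Step 1**
Reactants: 1 phenyl vinyl sulfone
Product: 2 2-(phenylsulfonyl)prop-2-en-1-ol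
Conditions: aq. HCHO (37%), DABCO (cat.), THF, rt
Reagents that add atoms: formaldehyde, C=O
Why: Morita–Baylis–Hillman reaction, in which DABCO adds reversibly to the vinyl sulfone, the α-sulfonyl carbanion is hydroxymethylated by formaldehyde and loss of the amine restores the alkene.

**Step 2**
Reactants: 2 2-(phenylsulfonyl)prop-2-en-1-ol
Product: 3 3-bromo-2-(phenylsulfonyl)prop-1-ene
Conditions: PBr3, Et2O, 0 °C
Reagents that add atoms: phosphorus tribromide, BrP(Br)Br
Why: Standard conversion of a primary allylic alcohol into the bromide via its phosphite ester (SN2); the electron-poor alkene is inert to the reagent.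

**Step 3**
Reactants: 4 (R)-carvone
Product: 6 (5R)-6-methylcarvone (C6 epimer mixture), via carvone lithium dienolate 5 (not isolated)
Conditions: LiN(i-Pr)2, THF, −78 °C; MeI, −78 → 0 °C
Reagents that add atoms: iodomethane, CI
Why: Kinetic α′-deprotonation of the enone gives the cross-conjugated dienolate, and its C-methylation (enolate alkylation) installs the future C20 methyl on C10; the epimer mixture is of no consequence because this carbon is planarised again in step 4.

**Step 4**
Reactants: 6 (5R)-6-methylcarvone; 3 3-bromo-2-(phenylsulfonyl)prop-1-ene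
Product: 8 (5S,6S)-2,6-dimethyl-6-[2-(phenylsulfonyl)prop-2-en-1-yl]-5-(prop-1-en-2-yl)cyclohex-2-en-1-one, via 6-methylcarvone lithium dienolate 7 (not isolated)
Conditions: LiN(i-Pr)2, THF/DMPU, −78 → 0 °C; then enolate added to 3, −78 °C
Reagents that add atoms: none
Why: Enolate alkylation by SN2′ addition–elimination on the sulfonylallyl bromide builds the quaternary C10, with the electrophile entering anti to the neighbouring C5 isopropenyl group (as known for allylation of 6-methylcarvone), so that the C1 arm is trans to C4 and the C20 methyl cis to it.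

**Step 5**
Reactants: 8 (5S,6S)-2,6-dimethyl-6-[2-(phenylsulfonyl)prop-2-en-1-yl]-5-(prop-1-en-2-yl)cyclohex-2-en-1-one
Product: 9 (4aS,8aS)-2,5,5,8a-tetramethyl-7-(phenylsulfonyl)-4a,5,6,7,8,8a-hexahydronaphthalen-1(4H)-one (C2 epimers)
Conditions: Fe(acac)3 (0.5 equiv), PhSiH3 (2.5 equiv), EtOH/(CH2OH)2 5:1, 0.02 M, 60 °C
Reagents that add atoms: none
Why: The iron hydride formed from Fe(acac)3 and PhSiH3 transfers a hydrogen atom to the CH2 terminus of the electron-rich 1,1-disubstituted isopropenyl group, which becomes the second methyl on C4 and leaves a nucleophilic tertiary radical at C4. This radical adds to the unsubstituted terminus C3 of the vinyl sulfone, forming C3–C4 and closing ring A (C4, C5, C10, C1, C2, C3) in the 6-endo-trig mode; the α-sulfonyl radical at C2 is then reduced by divalent iron to the carbanion and protonated by ethanol, which returns trivalent iron. The closest known reaction type is the metal-hydride HAT-initiated reductive olefin coupling (radical Giese addition) of donor olefins with acrylates, enones and vinyl sulfones, including ring-forming cases. The only new stereocentre is C2, which is uncontrolled and erased in step 8; the trans ring fusion is inherited, because the C4 radical on C5 and the C1 arm on C10 are trans on ring B and can only bridge to a trans-decalin. The step needs chemoselective HAT at the isopropenyl group over the two electron-poor alkenes and 6-endo over 5-exo attack: the first rests on the preference of the hydride for the olefin that gives a tertiary alkyl radical, the second on polarity matching, since attack at C3 gives a sulfonyl-stabilised radical whereas 5-exo attack at C2 would meet a fully substituted carbon and give a primary radical. High dilution suppresses intermolecular addition, and the enone is kept as the handle for C8, C9 and C11.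

**Step 6**
Reactants: 9 sulfonyl enone
Product: 10 2-(phenylsulfonyl)drima-7,9(11)-diene (C2 epimers)
Conditions: Ph3PCH3Br, KOt-Bu, toluene, 90 °C
Reagents that add atoms: methyltriphenylphosphonium bromide, C[P+](c1ccccc1)(c1ccccc1)c1ccccc1.[Br-] (delivers CH2 as its ylide)
Why: Wittig methylenation with salt-free methylenetriphenylphosphorane in hot toluene, conditions that serve for hindered ketones such as camphor, on a ketone that has no α-hydrogen (C10 quaternary, C8 sp2), turns C9=O into C9=C11H2.

**Step 7**
Reactants: 10 2-(phenylsulfonyl)drima-7,9(11)-diene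
Product: 12 2-(phenylsulfonyl)drimenol (C2 epimers), via B-alkyl-9-BBN adduct 11 (not isolated)
Conditions: 9-BBN, THF, 0 → 60 °C; then NaOH, H2O2, 0 °C → rt
Reagents that add atoms: hydrogen peroxide, OO; 9-BBN, B1C2CCCC1CCC2 (its boron is carried only in 11)
Why: Hydroboration–oxidation places boron on the terminal C11 and hydrogen on C9 of the 1,1-disubstituted diene terminus and leaves the trisubstituted C7=C8 alone; the borane approaches from the α-face, opposite the axial C20 methyl on the adjacent C10, so H-9 is α and C11 β (equatorial).

**Step 8**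
Reactants: 12 2-(phenylsulfonyl)drimenol
Product: 13 (−)-drimenol
Conditions: Mg turnings, MeOH, 50 °C
Reagents that add atoms: none
Why: Reductive desulfonylation by electron transfer from magnesium cleaves the C2–S bond and methanol protonates C2, which removes the only uncontrolled stereocentre; the isolated trisubstituted alkene and the primary alcohol are inert, and the known natural product serves as a checkpoint for C5, C9 and C10.

**Step 9**
Reactants: 13 (−)-drimenol
Product: 14 drimenal (drim-7-en-11-al)
Conditions: Dess–Martin periodinane, NaHCO3, CH2Cl2, 0 °C; used crude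
Reagents that add atoms: none
Why: Dess–Martin oxidation under bicarbonate buffering gives the β,γ-unsaturated aldehyde without acid or base strong enough to epimerise C9 or to move C7=C8 into conjugation.

**Step 10**
Reactants: 15 3-methylglutaric anhydride
Product: 16 (S)-5-methoxy-3-methyl-5-oxopentanoic acid
Conditions: MeOH (10 equiv), (DHQD)2AQN [hydroquinidine anthraquinone-1,4-diyl diether] (30 mol %), Et2O, −40 °C
Reagents that add atoms: methanol, CO
Why: Cinchona-alkaloid-catalysed enantioselective alcoholysis (desymmetrisation of a prochiral cyclic anhydride) delivers methanol by general-base catalysis to one of the two enantiotopic carbonyl groups and so sets the centre that becomes C13; enantiomeric purity can be raised by crystallising an amine salt of the hemiester if needed.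

**Step 11**
Reactants: 16 (S)-hemiester
Product: 17 methyl (R)-4-bromo-3-methylbutanoate
Conditions: HgO, Br2, CCl4, reflux, dark
Reagents that add atoms: bromine, BrBr
Why: Hunsdiecker-type decarboxylative bromination (Cristol–Firth variant) passes through an acyl hypobromite and a primary radical remote from the stereocentre, which is untouched; the descriptor changes to R only because CH2Br outranks CH2CO2Me.

**Step 12**
Reactants: 17 methyl (R)-4-bromo-3-methylbutanoate
Product: 18 [(2R)-4-methoxy-2-methyl-4-oxobutyl]triphenylphosphonium bromide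
Conditions: PPh3, MeCN, reflux
Reagents that add atoms: triphenylphosphine, c1ccc(cc1)P(c1ccccc1)c1ccccc1
Why: SN2 quaternisation of triphenylphosphine by the primary bromide, slowed but not prevented by β-branching; the crystalline salt also offers a chance to upgrade purity.

**Step 13**
Reactants: 18 phosphonium bromide; 14 drimenal
Product: 20 methyl (11Z,13R)-labda-7,11-dien-15-oate, via phosphorus ylide 19 (not isolated)
Conditions: NaN(SiMe3)2 (1.0 equiv), THF, −78 → 0 °C; then 14, −78 °C → rt
Reagents that add atoms: none
Why: Wittig olefination with a non-stabilised ylide, formed with exactly one equivalent of base so that no free amide meets the enolisable aldehyde, forms C11=C12 (Z expected, geometry irrelevant); C13 is not acidic and keeps its configuration, the descriptor R reflecting only the sp2 neighbour.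

**Step 14**
Reactants: 20 methyl (11Z,13R)-labda-7,11-dien-15-oate
Product: 21 methyl (13S)-labd-7-en-15-oate
Conditions: H2 (4 atm), RhCl(PPh3)3 (10 mol %), benzene/EtOH, rt
Reagents that add atoms: none
Why: Homogeneous hydrogenation with RhCl(PPh3)3 discriminates by substitution, reducing the 1,2-disubstituted C11=C12 and leaving the hindered trisubstituted C7=C8 in place and unisomerised.

**Step 15**
Reactants: 21 methyl (13S)-labd-7-en-15-oate
Product: 22 methyl labdanolate
Conditions: Mn(dpm)3 [dpm = 2,2,6,6-tetramethylheptane-3,5-dionate] (10 mol %), PhSiH3, O2 (1 atm), i-PrOH, 0 °C → rt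
Reagents that add atoms: dioxygen, O=O
Why: Mukaiyama hydration: hydrogen-atom transfer to C7 gives the tertiary C8 radical (Markovnikov), which should be captured by O2 on the α-face, away from the syn-axial C20 methyl, and reduced to the alcohol, giving 8α-OH with the C17 methyl β.

**Step 16**
Reactants: 22 methyl labdanolate
Product: 23 labdanolic acid
Conditions: LiOH, THF/MeOH/H2O, rt; then aq. HCl to pH 3
Reagents that add atoms: lithium hydroxide, [Li+].[OH-]
Why: Saponification of an unhindered methyl ester leaves the tertiary alcohol and all stereocentres untouched and gives a known natural product as a second checkpoint.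

**Step 17**
Reactants: 23 labdanolic acid
Product: 25 8-O-formyllabdanolic acid (target), via C15 mixed formic anhydride 24 (not isolated)
Conditions: AcOCHO (preformed, excess), pyridine, DMAP (cat.), CH2Cl2, 0 °C → rt; then H2O/THF, rt
Reagents that add atoms: acetic formic anhydride, CC(=O)OC=O
Why: DMAP-catalysed formyl transfer from the more electrophilic formyl carbonyl of the mixed anhydride acylates the tertiary C8 alcohol with retention at C8; the carboxylic acid is activated only transiently as a mixed anhydride, which water cleaves at work-up while the hindered tertiary formate survives.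

**Compound list**

1 | phenyl vinyl sulfone | C=CS(=O)(=O)c1ccccc1 | starting material
2 | 2-(phenylsulfonyl)prop-2-en-1-ol | C=C(CO)S(=O)(=O)c1ccccc1 | intermediate
3 | 3-bromo-2-(phenylsulfonyl)prop-1-ene [2-(phenylsulfonyl)allyl bromide] | C=C(CBr)S(=O)(=O)c1ccccc1 | intermediate
4 | (R)-carvone | C=C(C)[C@@H]1CC=C(C)C(=O)C1 | starting material
5 | cross-conjugated lithium dienolate of (R)-carvone (O–Li on C9, C9=C10) | C=C(C)[C@@H]1CC=C(C)C(O[Li])=C1 | intermediate (not isolated)
6 | (5R)-2,6-dimethyl-5-(prop-1-en-2-yl)cyclohex-2-en-1-one (6-methylcarvone, C6 epimers) | C=C(C)[C@@H]1CC=C(C)C(=O)C1C | intermediate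
7 | lithium dienolate of 6-methylcarvone (O–Li on C9, C9=C10) | C=C(C)[C@@H]1CC=C(C)C(O[Li])=C1C | intermediate (not isolated)
8 | (5S,6S)-2,6-dimethyl-6-[2-(phenylsulfonyl)prop-2-en-1-yl]-5-(prop-1-en-2-yl)cyclohex-2-en-1-one (arm trans to isopropenyl) | C=C(C)[C@@H]1CC=C(C)C(=O)[C@@]1(C)CC(=C)S(=O)(=O)c2ccccc2 | intermediate (key-step precursor)
9 | (4aS,8aS)-2,5,5,8a-tetramethyl-7-(phenylsulfonyl)-4a,5,6,7,8,8a-hexahydronaphthalen-1(4H)-one (trans-fused, C2 epimers) | O=C1[C@@]2(C)CC(S(=O)(=O)c3ccccc3)CC(C)(C)[C@@H]2CC=C1C | intermediate (key-step product)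
10 | (4aS,8aS)-2,5,5,8a-tetramethyl-1-methylidene-7-(phenylsulfonyl)-1,4,4a,5,6,7,8,8a-octahydronaphthalene [2-(phenylsulfonyl)drima-7,9(11)-diene] | C=C1[C@@]2(C)CC(S(=O)(=O)c3ccccc3)CC(C)(C)[C@@H]2CC=C1C | intermediate
11 | B-[2-(phenylsulfonyl)drim-7-en-11-yl]-9-borabicyclo[3.3.1]nonane (H-9α) | C1CC2CCCC(C1)B2C[C@@H]3[C@@]4(C)CC(S(=O)(=O)c5ccccc5)CC(C)(C)[C@@H]4CC=C3C | intermediate (not isolated)
12 | [(1S,4aS,8aS)-2,5,5,8a-tetramethyl-7-(phenylsulfonyl)-1,4,4a,5,6,7,8,8a-octahydronaphthalen-1-yl]methanol [2-(phenylsulfonyl)drimenol] | OC[C@@H]1[C@@]2(C)CC(S(=O)(=O)c3ccccc3)CC(C)(C)[C@@H]2CC=C1C | intermediate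
13 | (−)-drimenol, [(1S,4aS,8aS)-2,5,5,8a-tetramethyl-1,4,4a,5,6,7,8,8a-octahydronaphthalen-1-yl]methanol | OC[C@@H]1[C@@]2(C)CCCC(C)(C)[C@@H]2CC=C1C | intermediate
14 | drimenal, (1S,4aS,8aS)-2,5,5,8a-tetramethyl-1,4,4a,5,6,7,8,8a-octahydronaphthalene-1-carbaldehyde | O=C[C@@H]1[C@@]2(C)CCCC(C)(C)[C@@H]2CC=C1C | intermediate
15 | 3-methylglutaric anhydride | CC1CC(=O)OC(=O)C1 | starting material
16 | (S)-5-methoxy-3-methyl-5-oxopentanoic acid [methyl hydrogen (S)-3-methylglutarate] | C[C@@H](CC(=O)O)CC(=O)OC | intermediate
17 | methyl (R)-4-bromo-3-methylbutanoate | C[C@@H](CBr)CC(=O)OC | intermediate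
18 | [(2R)-4-methoxy-2-methyl-4-oxobutyl]triphenylphosphonium bromide | C[C@@H](C[P+](c1ccccc1)(c1ccccc1)c1ccccc1)CC(=O)OC.[Br-] | intermediate
19 | methyl (R)-3-methyl-4-(triphenyl-λ5-phosphanylidene)butanoate (ylide) | C[C@@H](C=P(c1ccccc1)(c1ccccc1)c1ccccc1)CC(=O)OC | intermediate (not isolated)
20 | methyl (3R,4Z)-3-methyl-5-[(1S,4aS,8aS)-2,5,5,8a-tetramethyl-1,4,4a,5,6,7,8,8a-octahydronaphthalen-1-yl]pent-4-enoate [methyl (11Z,13R)-labda-7,11-dien-15-oate] | C[C@@H](/C=C\[C@@H]1[C@@]2(C)CCCC(C)(C)[C@@H]2CC=C1C)CC(=O)OC | intermediate
21 | methyl (13S)-labd-7-en-15-oate | C[C@@H](CC[C@@H]1[C@@]2(C)CCCC(C)(C)[C@@H]2CC=C1C)CC(=O)OC | intermediate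
22 | methyl labdanolate, methyl (3S)-5-[(1R,2R,4aS,8aS)-2-hydroxy-2,5,5,8a-tetramethyldecahydronaphthalen-1-yl]-3-methylpentanoate | C[C@@H](CC[C@@H]1[C@@]2(C)CCCC(C)(C)[C@@H]2CC[C@@]1(C)O)CC(=O)OC | intermediate
23 | labdanolic acid | C[C@@H](CC[C@@H]1[C@@]2(C)CCCC(C)(C)[C@@H]2CC[C@@]1(C)O)CC(=O)O | intermediate
24 | 8-O-formyllabdanolic formic anhydride (C15 mixed anhydride) | C[C@@H](CC[C@@H]1[C@@]2(C)CCCC(C)(C)[C@@H]2CC[C@@]1(C)OC=O)CC(=O)OC=O | intermediate (not isolated)
25 | (3S)-5-[(1R,2R,4aS,8aS)-2-(formyloxy)-2,5,5,8a-tetramethyldecahydronaphthalen-1-yl]-3-methylpentanoic acid | C[C@@H](CC[C@@H]1[C@@]2(C)CCCC(C)(C)[C@@H]2CC[C@@]1(C)OC=O)CC(=O)O | target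

**Step count**

Total: 17 steps. Longest linear sequence: 13 steps (phenyl vinyl sulfone to 25 through steps 1, 2, 4–9 and 13–17); 12 steps counted from (R)-carvone.

**Steps most likely to fail**

1. Step 5. Hydrogen-atom transfer may go to the vinyl sulfone or the enone instead of the isopropenyl group, or the C4 radical may be reduced before it cyclises. The fallback sets out from 8. Markovnikov addition of HBr (HBr in AcOH, CH2Cl2, 0 °C, as in the classical hydrobromination of carvone) should give the tertiary bromide (5R,6S)-5-(2-bromopropan-2-yl)-2,6-dimethyl-6-[2-(phenylsulfonyl)prop-2-en-1-yl]cyclohex-2-en-1-one F1. Slow addition of Bu3SnH with AIBN in refluxing benzene then generates the same C4 radical by bromine abstraction. It should close ring A 6-endo onto the vinyl sulfone and be reduced by the stannane, rejoining the route at 9.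

2. Step 13. The ylide may deprotonate the β,γ-unsaturated aldehyde at C9, with epimerisation or migration of C7=C8 into conjugation competing with a slow olefination between two hindered partners. The fallback sets out from 13 and uses bromo ester 17 as partner. Appel bromination (CBr4, PPh3, CH2Cl2) should give 11-bromodrim-7-ene F2. Magnesium in THF converts it into drim-7-en-11-ylmagnesium bromide F3, whose open homoallylic form is favoured. Copper-catalysed sp3–sp3 coupling with 17 (Li2CuCl4 cat., THF/NMP, 0 °C, conditions under which esters are tolerated) forms C11–C12 directly and comes back at 21, bypassing 14 and 18–20.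

3. Step 15. Capture of the planar C8 radical by O2 may show poor facial selectivity (β-attack gives the 8-epimer), and over-oxidation is possible. The fallback sets out from 21. Epoxidation with mCPBA (NaHCO3, CH2Cl2, 0 °C) occurs on the α-face, away from the C20 methyl, and gives methyl (13S)-7α,8α-epoxylabdan-15-oate F4. LiAlH4 in THF delivers hydride to the secondary C7, so the C8–O bond and its α-configuration are retained, and also reduces the ester, giving (13S)-labdane-8α,15-diol F5. Chemoselective oxidation of the primary alcohol (TEMPO cat., NaOCl cat., NaClO2, MeCN/phosphate buffer) then returns to the route at 23, and step 16 is not needed.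

**Further compounds**

F1 | step 5 | (5R,6S)-5-(2-bromopropan-2-yl)-2,6-dimethyl-6-[2-(phenylsulfonyl)prop-2-en-1-yl]cyclohex-2-en-1-one | CC(C)(Br)[C@@H]1CC=C(C)C(=O)[C@@]1(C)CC(=C)S(=O)(=O)c2ccccc2
F2 | step 13 | 11-bromodrim-7-ene, (1S,4aS,8aS)-1-(bromomethyl)-2,5,5,8a-tetramethyl-1,4,4a,5,6,7,8,8a-octahydronaphthalene | BrC[C@@H]1[C@@]2(C)CCCC(C)(C)[C@@H]2CC=C1C
F3 | step 13 | drim-7-en-11-ylmagnesium bromide | Br[Mg]C[C@@H]1[C@@]2(C)CCCC(C)(C)[C@@H]2CC=C1C
F4 | step 15 | methyl (13S)-7α,8α-epoxylabdan-15-oate | C[C@@H](CC[C@@H]1[C@@]2(C)CCCC(C)(C)[C@@H]2C[C@H]3O[C@@]13C)CC(=O)OC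
F5 | step 15 | (13S)-labdane-8α,15-diol | C[C@@H](CC[C@@H]1[C@@]2(C)CCCC(C)(C)[C@@H]2CC[C@@]1(C)O)CCO
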